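**Retrosynthetic overview**

- Target 15 comes from dienyl butenolide 14 by hydrogenation of the side-chain C15=C16 alkene only; the tetrasubstituted ring alkene C3=C4 is kept.
- Feature: the ring atoms O1, C2(=O), C3 with its CH3, C4 and C5H2 of the 2(5H)-furanone are exactly 2-methylbuta-2,3-dienoic acid 13. Its central allene carbon (ring C4) lacks only the C16 chain.
- The only ring is therefore closed once, in step 7: 13 and (E)-alkenyl iodide 8 are joined under Pd catalysis, forming C4–C16 and O1–C5 in one operation.
- Iodide 8 comes from terminal alkyne 6 (hydrozirconation–iodination), made by acetylation and alkyne zipper from (S)-hexadec-4-yn-2-ol 4, itself from lithiated 1-tridecyne and (S)-propylene oxide, the source of the only stereocenter.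
- Acid 13 comes from ethyl allenoate 12 by saponification; 12 comes from Wittig reaction of phosphorane 9 with ketene generated from acetyl chloride.

Key step: step 7

Remark: the geometry of the side-chain alkene in 8 and 14 has no bearing on the target, because step 8 saturates it; E is specified because hydrozirconation delivers it.

**Route**

Step 1
Reactants: 1 1-tridecyne; 2 (S)-propylene oxide
Product: 4 (S)-hexadec-4-yn-2-ol, via lithium tridec-1-yn-1-ide 3 (not isolated)
Conditions: n-BuLi, THF, −78 °C; then 2, DMPU, −78 °C → rt; H2O
Reagents that add atoms: none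
Why: Alkynylation of a terminal epoxide, in which the lithium acetylide opens 2 by SN2 attack at the unsubstituted CH2, so the C–O stereocenter is not touched and its (S) configuration passes from 2 into 4.

Step 2
Reactants: 4 (S)-hexadec-4-yn-2-ol
Product: 5 (S)-hexadec-15-yn-2-ol
Conditions: KH (4 equiv), H2N(CH2)3NH2, rt (forms KNH(CH2)3NH2); then 4, 0 °C → rt; H2O
Reagents that add atoms: none
Why: Alkyne zipper reaction, in which KNH(CH2)3NH2 moves the triple bond along the chain by repeated propargyl–allenyl proton shifts until the terminal alkyne is trapped as its potassium acetylide, while the C2 alkoxide carbon blocks migration the other way and is never deprotonated, so (S) is retained.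

Step 3
Reactants: 5 (S)-hexadec-15-yn-2-ol
Product: 6 (S)-hexadec-15-yn-2-yl acetate
Conditions: Ac2O, pyridine, DMAP (cat.), CH2Cl2, 0 °C → rt
Reagents that add atoms: acetic anhydride, CC(=O)OC(C)=O
Why: DMAP-catalysed O-acylation of the secondary alcohol, which does not break the C2–O bond and therefore retains configuration.

Step 4
Reactants: 6 (S)-hexadec-15-yn-2-yl acetate
Product: 8 (2S,15E)-16-iodohexadec-15-en-2-yl acetate, via alkenylzirconocene chloride 7 (not isolated)
Conditions: Cp2Zr(H)Cl (1.2 equiv), THF, rt, dark; then I2, 0 °C
Reagents that add atoms: iodine, II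
Why: Hydrozirconation of the terminal alkyne is a syn addition that places zirconium on the terminal carbon, and iodinolysis of the C–Zr bond with retention should give the (E)-1-iodoalkene; alkyne insertion is much faster than hydride attack on the acetate when the reagent is kept near one equivalent.

Step 5
Reactants: 9 ethyl 2-(triphenylphosphoranylidene)propanoate; 10 acetyl chloride
Product: 12 ethyl 2-methylbuta-2,3-dienoate, via ketene 11 (not isolated)
Conditions: Et3N, CH2Cl2, 0 °C → rt
Reagents that add atoms: none
Why: Et3N dehydrochlorinates acetyl chloride to ketene, whose C=O undergoes Wittig olefination with the stabilised ylide 9 to give the allenoate.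

Step 6
Reactants: 12 ethyl 2-methylbuta-2,3-dienoate
Product: 13 2-methylbuta-2,3-dienoic acid
Conditions: LiOH, THF/H2O, 0 °C → rt; then 1 M HCl to pH 2
Reagents that add atoms: lithium hydroxide, [Li+].[OH-]
Why: Ester saponification; C2 carries no hydrogen, so base cannot isomerise the allene to an alkyne, and the low temperature limits conjugate addition of hydroxide.

Step 7
Reactants: 13 2-methylbuta-2,3-dienoic acid (1.5 equiv); 8 (2S,15E)-16-iodohexadec-15-en-2-yl acetate
Product: 14 (2S,15E)-16-(4-methyl-5-oxo-2,5-dihydrofuran-3-yl)hexadec-15-en-2-yl acetate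
Conditions: Pd(PPh3)4 (5 mol%), Ag2CO3 (10 mol%), K2CO3 (2 equiv), MeCN, 70 °C
Reagents that add atoms: none
Why: Oxidative addition of the C–I bond of 8 to zerovalent palladium gives an (E)-alkenyl complex of divalent palladium, which adds across the allene of the carboxylate of 13 with the alkenyl group going to the central carbon, giving a π-allylpalladium whose termini are C(CH3)(CO2−) and CH2. The carboxylate oxygen then attacks the CH2 terminus and releases zerovalent palladium; the alternative order, anti attack of the carboxylate on the allene bound to the alkenylpalladium followed by C–C reductive elimination, leads to the same product. The closest known reaction type is the Pd(PPh3)4/Ag2CO3-cocatalysed coupling–cyclisation of 2,3-allenoic acids with aryl and alkenyl halides to 4-substituted 2(5H)-furanones. The single ring closes by O1–C5 bond formation, a five-membered lactonisation that amounts to intramolecular allylic substitution on the π-allyl, and no other ring size is open because the second allyl terminus carries the carboxyl group itself. No stereocenter is formed, and the acetate-bearing C2 of 8 is remote and untouched, as is the E geometry of the alkenyl group. The step needs the alkenyl group on the central allene carbon, which is the intrinsic regiochemistry of allene carbopalladation, and coupling faster than cycloisomerisation of 13 without coupling, which the reactive alkenyl iodide and the excess of 13 should secure.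

Step 8
Reactants: 14 (2S,15E)-16-(4-methyl-5-oxo-2,5-dihydrofuran-3-yl)hexadec-15-en-2-yl acetate
Product: 15 (2S)-16-(4-methyl-5-oxo-2,5-dihydrofuran-3-yl)hexadecan-2-yl acetate (target)
Conditions: H2 (1 atm), RhCl(PPh3)3 (10 mol%), benzene/EtOH 1:1, rt
Reagents that add atoms: none
Why: Homogeneous hydrogenation with RhCl(PPh3)3 is governed by alkene substitution, so the 1,2-disubstituted side-chain alkene should be reduced while the tetrasubstituted conjugated ring alkene does not bind the metal, and the lactone C5–O bond, the acetate and the C2 stereocenter are left alone.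

**Compound list**

1 | 1-tridecyne | C#CCCCCCCCCCCC | starting material
2 | (S)-propylene oxide | C[C@H]1CO1 | starting material
3 | lithium tridec-1-yn-1-ide | [Li]C#CCCCCCCCCCCC | intermediate
4 | (S)-hexadec-4-yn-2-ol | C[C@H](O)CC#CCCCCCCCCCCC | intermediate
5 | (S)-hexadec-15-yn-2-ol | C[C@H](O)CCCCCCCCCCCCC#C | intermediate
6 | (S)-hexadec-15-yn-2-yl acetate | C[C@H](OC(C)=O)CCCCCCCCCCCCC#C | intermediate
7 | chlorobis(cyclopentadienyl)[(1E,15S)-15-acetoxyhexadec-1-en-1-yl]zirconium | C[C@H](OC(C)=O)CCCCCCCCCCCC/C=C/[Zr](Cl)(C1C=CC=C1)C1C=CC=C1 | intermediate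
8 | (2S,15E)-16-iodohexadec-15-en-2-yl acetate | C[C@H](OC(C)=O)CCCCCCCCCCCC/C=C/I | intermediate
9 | ethyl 2-(triphenylphosphoranylidene)propanoate | CCOC(=O)C(C)=P(c1ccccc1)(c1ccccc1)c1ccccc1 | starting material
10 | acetyl chloride | CC(=O)Cl | starting material
11 | ketene | C=C=O | intermediate
12 | ethyl 2-methylbuta-2,3-dienoate | C=C=C(C)C(=O)OCC | intermediate
13 | 2-methylbuta-2,3-dienoic acid | C=C=C(C)C(=O)O | intermediate
14 | (2S,15E)-16-(4-methyl-5-oxo-2,5-dihydrofuran-3-yl)hexadec-15-en-2-yl acetate | C[C@H](OC(C)=O)CCCCCCCCCCCC/C=C/C1=C(C)C(=O)OC1 | intermediate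
15 | (2S)-16-(4-methyl-5-oxo-2,5-dihydrofuran-3-yl)hexadecan-2-yl acetate | CC(=O)O[C@@H](C)CCCCCCCCCCCCCCC1=C(C)C(=O)OC1 | target

**Step count**

Total steps: 8. Longest linear sequence: 6 (steps 1, 2, 3, 4, 7, 8); the acid branch is steps 5 and 6.

**Steps most likely to fail**

1. Step 7 (coupling–cyclisation). Cycloisomerisation of the allenoic acid without coupling, or oligomerisation of the electron-poor allene, may outrun carbopalladation, so that the iodide is left unused.
Fallback, setting out from 13 and 6 and coming back at 14: 13 is bromolactonised with CuBr2 in acetone/H2O at 65 °C to 4-bromo-3-methylfuran-2(5H)-one F1. Alkyne 6 is hydroborated with pinacolborane (Cp2Zr(H)Cl cat., Et3N cat., rt) to (2S,15E)-16-(4,4,5,5-tetramethyl-1,3,2-dioxaborolan-2-yl)hexadec-15-en-2-yl acetate F2. Suzuki–Miyaura coupling of F1 with F2 (Pd(PPh3)4, K3PO4, THF/H2O, 50 °C) should give 14, with the ring made before the C–C bond instead of together with it.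

2. Step 8 (selective hydrogenation). Addition of hydrogen across the whole dienoate with migration of the ring alkene, slow turnover through chelation of the diene to rhodium, or partial reduction of the ring alkene may erode selectivity.
Fallback, setting out from 6 and 13 and coming back at 15: 6 is semihydrogenated (H2, Pd/CaCO3 poisoned with Pb(OAc)2, quinoline, hexane) to (S)-hexadec-15-en-2-yl acetate F3. F3 is hydroborated with 9-BBN in THF to (S)-16-(9-borabicyclo[3.3.1]nonan-9-yl)hexadecan-2-yl acetate F4. B-alkyl Suzuki–Miyaura coupling of F4 with 4-bromo-3-methylfuran-2(5H)-one F1 (made from 13 with CuBr2 as above) under PdCl2(dppf), K3PO4, DMF/THF/H2O, rt → 50 °C should give 15 directly, so no side-chain alkene has to be reduced next to the butenolide.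

3. Step 4 (hydrozirconation–iodination). Reduction of the acetate by the zirconium hydride, or protonolysis of the alkenylzirconium before iodine is added, may compete with clean formation of the iodide.
Fallback, setting out from 6 and coming back at 8: radical hydrostannation of 6 (Bu3SnH, AIBN, toluene, 90 °C; esters are inert) should give mainly (2S,15E)-16-(tributylstannyl)hexadec-15-en-2-yl acetate F5. Iododestannylation (I2, CH2Cl2, 0 °C) then gives 8; any Z isomer carried along is harmless because step 8 removes the alkene.

**Further compounds**

F1 | step 7 | 4-bromo-3-methylfuran-2(5H)-one | CC1=C(Br)COC1=O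
F2 | step 7 | (2S,15E)-16-(4,4,5,5-tetramethyl-1,3,2-dioxaborolan-2-yl)hexadec-15-en-2-yl acetate | C[C@H](OC(C)=O)CCCCCCCCCCCC/C=C/B1OC(C)(C)C(C)(C)O1
F3 | step 8 | (S)-hexadec-15-en-2-yl acetate | C[C@H](OC(C)=O)CCCCCCCCCCCCC=C
F4 | step 8 | (S)-16-(9-borabicyclo[3.3.1]nonan-9-yl)hexadecan-2-yl acetate | C[C@H](OC(C)=O)CCCCCCCCCCCCCCB1C2CCCC1CCC2
F5 | step 4 | (2S,15E)-16-(tributylstannyl)hexadec-15-en-2-yl acetate | C[C@H](OC(C)=O)CCCCCCCCCCCC/C=C/[Sn](CCCC)(CCCC)CCCC
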